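Ring C (C2'–C3'–C4'–C5'–C6') bears two carbon substituents on adjacent atoms, C7' on C6' and C1' on C2', trans to each other and flanking the oxygenated C3'. This is what a five-membered enone gives when its β-carbon and then its α-carbon are substituted. Everything therefore rests on the C6'–C7' and C2'–C1' disconnections: one flask unites the parent cyclopentenone, an isopropenyl Grignard reagent and a methylenemalonate ester under a chiral copper catalyst, setting C6' (catalyst) and C2' (relay) and installing C1, C1', C7' and C8'. Methyl addition at C3', radical 6-endo closure of ring B (C1–C1'–C2'–C6'–C7'–C8'), hydration at C7' and a Claisen annulation/diprenylation for ring A follow.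

Key step: step 3

Remark: ring A is numbered C1 (spiro), C2 (C=O beside the acetyl-bearing C3), C4 (enol carbon), C5 (diprenyl carbon), C6 (C=O); ring B of the trans-hydrindane is assumed to be a chair with equatorial ring-fusion bonds, which makes the C7' methyl and the C1–C2 bond axial (syn to each other) and the C7' hydroxyl and the C1–C6 bond equatorial; ring A is drawn as an enol, one of several tautomers of the same compound; the sense of induction of the named ligand with an alkenyl Grignard reagent on the five-membered enone is assumed, and its (S)-(RP) enantiomer would be used instead if a trial addition showed the opposite sense.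

Step 1
Reactants: 1 2-bromopropene
Product: 2 isopropenylmagnesium bromide (prop-1-en-2-ylmagnesium bromide), titrated solution
Conditions: Mg turnings, I2 (cat.), 2-MeTHF, 40–50 °C
Reagents that add atoms: magnesium, [Mg]
Why: Grignard formation by insertion of magnesium into the vinylic C–Br bond is routine in a cyclic ether, and 2-MeTHF is chosen because the small amount carried into the copper-catalysed step should be tolerated better than THF.

Step 2
Reactants: 3 dimethyl malonate
Product: 5 dimethyl methylenemalonate, via dimethyl 2-(hydroxymethyl)malonate 4 (not isolated)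
Conditions: (CH2O)n, Cu(OAc)2 (cat.), KOAc, AcOH, 100 °C; then distillation under reduced pressure with thermal cracking of oligomers; kept at −20 °C and used within hours
Reagents that add atoms: formaldehyde (as paraformaldehyde), C=O
Why: Knoevenagel condensation (hydroxymethylation to 4, then dehydration) gives the methylene compound, whose oligomers revert to monomer on heating so that fresh distillate is monomeric.

Step 3
Reactants: 6 cyclopent-2-en-1-one; 2 isopropenylmagnesium bromide; 5 dimethyl methylenemalonate
Product: 9 dimethyl 2-{[(1S,5R)-2-oxo-5-(prop-1-en-2-yl)cyclopentyl]methyl}malonate (C2'/C6' trans), via magnesium enolate 7 (not isolated), via malonate magnesium enolate 8 (not isolated)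
Conditions: CuBr·SMe2 (5 mol %), (R)-1-[(SP)-2-(diphenylphosphino)ferrocenyl]ethyldicyclohexylphosphine (6 mol %), t-BuOMe, −78 °C, 2 (1.1 equiv) added over 2 h; then 5 (1.05 equiv, precooled solution), −78 → −60 °C; sat. aq. NH4Cl at −78 °C
Reagents that add atoms: isopropenylmagnesium bromide (2), CC(=C)[Mg]Br; dimethyl methylenemalonate (5), C=C(C(=O)OC)C(=O)OC
Why: The copper–diphosphine complex is alkenylated by 2 to a chiral cuprate that binds the enone as a π-complex, adds oxidatively at the β-carbon (a trivalent copper σ-intermediate) and eliminates reductively to forge C6'–C7', leaving the regiodefined magnesium enolate 7; its α-carbon C2' then attacks the unsubstituted CH2 terminus of 5 in a Michael addition (C2'–C1'), and the stabilised malonate enolate 8 is protonated on quench. The closest known reaction type is the copper-catalysed enantioselective conjugate addition of Grignard reagents to cyclic enones with capture of the magnesium enolate in the same flask by a Michael acceptor. No ring is closed in this step. C6' is set by the chiral ligand on copper (catalyst control, both ligand enantiomers being commercial), and C2' is set by the new C6' substituent, because the acceptor approaches the enolate face anti to the isopropenyl group, which is also the thermodynamic trans arrangement of an epimerisable α-centre. The step needs conjugate addition to outrun carbonyl addition and the uncatalysed background reaction, which slow addition of 2 in the cold to the preformed catalyst should secure, and it needs a single Michael addition, which the lower nucleophilicity of enolate 8 compared with enolate 7 and the near-stoichiometric charge of 5 should secure.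

Step 4
Reactants: 9 dimethyl 2-{[(1S,5R)-2-oxo-5-(prop-1-en-2-yl)cyclopentyl]methyl}malonate
Product: 10 dimethyl 2-{[(1S,2R,5R)-2-hydroxy-2-methyl-5-(prop-1-en-2-yl)cyclopentyl]methyl}malonate
Conditions: MeMgBr (3.2 equiv), anhydrous CeCl3 (3.2 equiv), THF, −78 °C; sat. aq. NH4Cl at −78 °C; crude used at once
Reagents that add atoms: methylmagnesium bromide, C[Mg]Br
Why: Organocerium 1,2-addition to a ketone in the presence of esters, in which the first equivalent removes the acidic malonate proton (shielding both esters and enlarging the C2' substituent) and the methyl group then attacks the C3' carbonyl from the face anti to the C2' side chain, as is usual for 2-substituted cyclopentanones, so that CH3 is trans and OH cis to C1' (3'R).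

Step 5
Reactants: 10 dimethyl 2-{[(1S,2R,5R)-2-hydroxy-2-methyl-5-(prop-1-en-2-yl)cyclopentyl]methyl}malonate
Product: 11 dimethyl 2-{[(1S,2R,5R)-2-[(tert-butyldimethylsilyl)oxy]-2-methyl-5-(prop-1-en-2-yl)cyclopentyl]methyl}malonate
Conditions: TBSOTf (1.5 equiv), 2,6-lutidine (3 equiv), CH2Cl2, −78 → 0 °C
Reagents that add atoms: tert-butyldimethylsilyl trifluoromethanesulfonate, CC(C)(C)[Si](C)(C)OS(=O)(=O)C(F)(F)F
Why: A silyl triflate with a hindered pyridine base silylates tertiary alcohols cleanly, and the ether blocks δ-lactonisation of the C3' hydroxyl onto the cis malonate ester, which would give a bicycle that could no longer close ring B.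

Step 6
Reactants: 11 dimethyl 2-{[(1S,2R,5R)-2-[(tert-butyldimethylsilyl)oxy]-2-methyl-5-(prop-1-en-2-yl)cyclopentyl]methyl}malonate
Product: 12 dimethyl (3R,3aS,7aR)-3-[(tert-butyldimethylsilyl)oxy]-3-methyl-7-methylideneoctahydro-5H-indene-5,5-dicarboxylate (trans-fused; indene C3 = C3', C3a = C2', C5 = C1, C7 = C7', C7a = C6')
Conditions: Mn(OAc)3·2H2O (2.2 equiv), Cu(OAc)2·H2O (1 equiv), AcOH, 60 °C
Reagents that add atoms: none
Why: Oxidative free-radical cyclisation of an unsaturated malonate, in which Mn(OAc)3 generates the electrophilic C1 radical, this closes 6-endo-trig onto the CH2 terminus (C8') of the 1,1-disubstituted alkene (the 5-exo mode would demand a trans-fused bicyclo[3.3.0]octane) and Cu(OAc)2, regenerated by the second equivalent of Mn(OAc)3, oxidises the tertiary C7' radical through an organocopper intermediate whose β-hydride loss favours the less substituted exocyclic alkene; the ring fusion is trans because C2' and C6' were set in step 3, and no new stereocentre arises.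

Step 7
Reactants: 12 dimethyl (3R,3aS,7aR)-3-[(tert-butyldimethylsilyl)oxy]-3-methyl-7-methylideneoctahydro-5H-indene-5,5-dicarboxylate
Product: 14 dimethyl (3R,3aS,7R,7aR)-3-[(tert-butyldimethylsilyl)oxy]-7-hydroxy-3,7-dimethyloctahydro-5H-indene-5,5-dicarboxylate, via C7' hydroperoxide 13 (not isolated)
Conditions: Mn(dpm)3 (dpm = dipivaloylmethanate, 10 mol %), PhSiH3 (2.5 equiv), O2 (1 atm), i-PrOH/CH2Cl2, 0 °C → rt; then PPh3
Reagents that add atoms: dioxygen, O=O
Why: Mukaiyama hydration, in which hydrogen-atom transfer to the CH2 terminus gives the tertiary C7' radical (so the step does not depend on where step 6 leaves the double bond around C7'), O2 should capture it on the equatorial face because the axial face is screened by the syn-axial CO2Me on C1, and PPh3 reduces hydroperoxide 13, which places OH equatorial and CH3 axial (7'R).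

Step 8
Reactants: 14 dimethyl (3R,3aS,7R,7aR)-3-[(tert-butyldimethylsilyl)oxy]-7-hydroxy-3,7-dimethyloctahydro-5H-indene-5,5-dicarboxylate; 15 acetylacetone (pentane-2,4-dione)
Product: 17 ring A trione TBS ether (3-acetyl-4-hydroxy-cyclohex-3-ene-2,6-dione spiro-fused at C1 (S) to the 3'-silyloxy-7'-hydroxy-3',7'-dimethyl-trans-hydrindane; C5 = CH2), via triketo ester 16 (not isolated)
Conditions: 15 (5 equiv), LiN(i-Pr)2 (11 equiv), THF, −78 → 0 °C; then 14, −78 °C → rt, then 50 °C; cold 1 M HCl work-up
Reagents that add atoms: acetylacetone (15), CC(=O)CC(C)=O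
Why: Two Claisen condensations in sequence, in which the terminal carbanion of dilithioacetylacetone acylates the exposed equatorial ester (C5–C6 bond, giving 16) and the central carbon C3 of the resulting triketone polyanion then closes onto the remaining axial ester in a Dieckmann-type step (C3–C2 bond), so that the spiro centre C1 (S) follows from the steric difference between the diastereotopic esters, the axial one being shielded by the syn-axial C7' methyl; the surplus base ionises the free C7' hydroxyl, whose equatorial alkoxide is held away from both esters by the rigid trans ring fusion.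

Step 9
Reactants: 17 ring A trione TBS ether
Product: 18 ring A trione diol (3-acetyl-4-hydroxy-cyclohex-3-ene-2,6-dione spiro-fused at C1 (S) to the (2'S,3'R,6'R,7'R)-3',7'-dihydroxy-3',7'-dimethyl-trans-hydrindane; C5 = CH2)
Conditions: 48% aq. HF, MeCN, 0 °C → rt
Reagents that add atoms: none
Why: Acidic fluoride cleaves the tertiary silyl ether through Si–F bond formation without harming the enolised trione or the tertiary alcohols, and the step is placed before prenylation so that the acid-sensitive prenyl groups are never exposed to it.

Step 10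
Reactants: 18 ring A trione diol; 19 prenyl bromide (1-bromo-3-methylbut-2-ene)
Product: 21 CNP0266834.1 (the target; 1S,2'S,3'R,6'R,7'R), via monoprenyl trione 20 (not isolated)
Conditions: 19 (2.3 equiv), NaOMe (3.2 equiv), MeOH, −10 → 0 °C; citrate buffer (pH 4) work-up
Reagents that add atoms: prenyl bromide (19), CC(C)=CCBr
Why: Two successive SN2 C-alkylations of the cyclic β-triketone anion at C5 (the first giving 20, which is still enolisable at C5), the only ring A carbon between two carbonyls that still carries hydrogen, in a protic medium that favours C- over O-alkylation as in the exhaustive C-alkylation of acylphloroglucinols; the tertiary alcohols stay un-ionised and no stereocentre is formed or touched.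

Compound list
1 | 2-bromopropene | CC(Br)=C | starting material
2 | isopropenylmagnesium bromide | CC(=C)[Mg]Br | intermediate
3 | dimethyl malonate | COC(=O)CC(=O)OC | starting material
4 | dimethyl 2-(hydroxymethyl)malonate | COC(=O)C(CO)C(=O)OC | intermediate (not isolated)
5 | dimethyl methylenemalonate | C=C(C(=O)OC)C(=O)OC | intermediate
6 | cyclopent-2-en-1-one | O=C1C=CCC1 | starting material
7 | bromomagnesium enolate of (R)-3-isopropenylcyclopentanone (enolate C3'=C2') | CC(=C)[C@@H]1CCC(O[Mg]Br)=C1 | intermediate (not isolated)
8 | bromomagnesium malonate enolate of the three-component adduct | COC(=O)C(C[C@H]1[C@@H](CCC1=O)C(C)=C)=C(OC)O[Mg]Br | intermediate (not isolated)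
9 | dimethyl 2-{[(1S,5R)-2-oxo-5-(prop-1-en-2-yl)cyclopentyl]methyl}malonate | COC(=O)C(C[C@H]1[C@@H](CCC1=O)C(C)=C)C(=O)OC | intermediate
10 | dimethyl 2-{[(1S,2R,5R)-2-hydroxy-2-methyl-5-(prop-1-en-2-yl)cyclopentyl]methyl}malonate | COC(=O)C(C[C@H]1[C@@H](CC[C@@]1(C)O)C(C)=C)C(=O)OC | intermediate
11 | dimethyl 2-{[(1S,2R,5R)-2-[(tert-butyldimethylsilyl)oxy]-2-methyl-5-(prop-1-en-2-yl)cyclopentyl]methyl}malonate | COC(=O)C(C[C@H]1[C@@H](CC[C@@]1(C)O[Si](C)(C)C(C)(C)C)C(C)=C)C(=O)OC | intermediate
12 | dimethyl (3R,3aS,7aR)-3-[(tert-butyldimethylsilyl)oxy]-3-methyl-7-methylideneoctahydro-5H-indene-5,5-dicarboxylate | COC(=O)C1(C(=O)OC)C[C@H]2[C@@H](CC[C@@]2(C)O[Si](C)(C)C(C)(C)C)C(=C)C1 | intermediate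
13 | dimethyl (3R,3aS,7R,7aR)-3-[(tert-butyldimethylsilyl)oxy]-7-hydroperoxy-3,7-dimethyloctahydro-5H-indene-5,5-dicarboxylate (C7' hydroperoxide, OOH equatorial) | COC(=O)C1(C(=O)OC)C[C@H]2[C@@H](CC[C@@]2(C)O[Si](C)(C)C(C)(C)C)[C@](C)(OO)C1 | intermediate (not isolated)
14 | dimethyl (3R,3aS,7R,7aR)-3-[(tert-butyldimethylsilyl)oxy]-7-hydroxy-3,7-dimethyloctahydro-5H-indene-5,5-dicarboxylate | COC(=O)C1(C(=O)OC)C[C@H]2[C@@H](CC[C@@]2(C)O[Si](C)(C)C(C)(C)C)[C@](C)(O)C1 | intermediate
15 | acetylacetone (pentane-2,4-dione) | CC(=O)CC(C)=O | starting material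
16 | methyl (3R,3aS,5S,7R,7aR)-3-[(tert-butyldimethylsilyl)oxy]-5-(3,5-dioxohexanoyl)-7-hydroxy-3,7-dimethyloctahydro-5H-indene-5-carboxylate (equatorial triketone chain, axial ester) | CC(=O)CC(=O)CC(=O)[C@@]1(C[C@H]2[C@@H](CC[C@@]2(C)O[Si](C)(C)C(C)(C)C)[C@](C)(O)C1)C(=O)OC | intermediate (not isolated)
17 | ring A trione TBS ether, C1 (S), C5 = CH2, C3'–OTBS, C7'–OH | CC(=O)C1=C(O)CC(=O)[C@@]2(C[C@H]3[C@@H](CC[C@@]3(C)O[Si](C)(C)C(C)(C)C)[C@](C)(O)C2)C1=O | intermediate
18 | ring A trione diol, C1 (S), C5 = CH2, (2'S,3'R,6'R,7'R) | CC(=O)C1=C(O)CC(=O)[C@@]2(C[C@H]3[C@@H](CC[C@@]3(C)O)[C@](C)(O)C2)C1=O | intermediate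
19 | prenyl bromide (1-bromo-3-methylbut-2-ene) | CC(C)=CCBr | starting material
20 | monoprenyl trione, C1 (S), one 3-methylbut-2-en-1-yl group on C5, drawn as its C3=C4/C5=C6 dienol | CC(=O)C1=C(O)C(CC=C(C)C)=C(O)[C@@]2(C[C@H]3[C@@H](CC[C@@]3(C)O)[C@](C)(O)C2)C1=O | intermediate (not isolated)
21 | CNP0266834.1: 3-acetyl-4-hydroxy-5,5-bis(3-methylbut-2-en-1-yl) ring A spiro-fused at C1 (S) to the (2'S,3'R,6'R,7'R)-3',7'-dihydroxy-3',7'-dimethyl-trans-hydrindane | CC(=O)C1=C(O)C(CC=C(C)C)(CC=C(C)C)C(=O)[C@@]2(C[C@H]3[C@@H](CC[C@@]3(C)O)[C@](C)(O)C2)C1=O | target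

Total step count: 10. Longest linear sequence: 9 steps (1 → 2 → 9 → 10 → 11 → 12 → 14 → 17 → 18 → 21; the branch from 3 to 5 is one step).

Steps most likely to fail

Step 3. Enantiocontrol may be lost through a fast uncatalysed addition of the alkenyl Grignard reagent, and the acceptor may be consumed by chain oligomerisation started by the product enolate. The fallback sets out from 2 and 5 and returns at 9, replacing catalyst control by substrate control. The isopropenyl group of 2 is transferred as a phosphine-ligated organocopper reagent (CuBr·SMe2, PBu3, THF, −78 °C) to commercial, enantiopure (S)-4-(tert-butyldimethylsilyloxy)cyclopent-2-en-1-one F1, anti to the silyloxy group. The enolate is captured by 5 anti to the new substituent to give the all-trans adduct dimethyl 2-{[(1S,2R,3S)-3-[(tert-butyldimethylsilyl)oxy]-5-oxo-2-(prop-1-en-2-yl)cyclopentyl]methyl}malonate F2. Warm aqueous AcOH in THF removes the silyl group and dehydrates the β-hydroxy ketone to the enone dimethyl 2-{[(1S,5R)-2-oxo-5-(prop-1-en-2-yl)cyclopent-3-en-1-yl]methyl}malonate F3. Conjugate reduction with [(Ph3P)CuH]6, which leaves the isolated isopropenyl alkene alone, then gives 9.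

Step 8. The dianion may attack the axial instead of the equatorial ester, which would invert C1, or ring closure may stall or divert to O-acylation. The fallback sets out from 14 and returns at 16 (and from there at 17), separating the two events. LiOH (1 equiv) in aqueous THF/MeOH should hydrolyse only the exposed equatorial ester to give the mono acid (3R,3aS,5S,7R,7aR)-3-[(tert-butyldimethylsilyl)oxy]-7-hydroxy-5-(methoxycarbonyl)-3,7-dimethyloctahydro-5H-indene-5-carboxylic acid F4, at which stage any regioisomer can be removed and the assignment checked. Carbonyldiimidazole converts F4 into the acyl imidazolide F5, which acylates the dianion of 15 at its terminal carbon to give 16 as an isolated compound. NaOMe in MeOH then closes ring A on the remaining axial ester to give 17.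

Step 7. Oxygen capture of the C7' radical may show poor facial selectivity; any axial-hydroxyl epimer would sit 1,3-diaxial to the axial ester and should lactonise, which at least makes it easy to remove. The fallback sets out from 12 and returns at 14, using a sterically more demanding polar reagent. mCPBA (NaHCO3, CH2Cl2, 0 °C) should epoxidise the exocyclic alkene from the open equatorial face to give the spiro-epoxide F6 (oxygen equatorial). Preformed sodium phenylselenide ((PhSe)2, NaBH4, EtOH) opens it at the CH2 carbon to the tertiary alcohol with a phenylselanylmethyl group on C7', F7. Bu3SnH with AIBN (toluene, 80 °C) cleaves the C–Se bond to leave the axial methyl group of 14.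

Further compounds
F1 | step 3 | (S)-4-(tert-butyldimethylsilyloxy)cyclopent-2-en-1-one | O=C1C=C[C@@H](O[Si](C)(C)C(C)(C)C)C1
F2 | step 3 | dimethyl 2-{[(1S,2R,3S)-3-[(tert-butyldimethylsilyl)oxy]-5-oxo-2-(prop-1-en-2-yl)cyclopentyl]methyl}malonate | COC(=O)C(C[C@H]1[C@@H]([C@@H](O[Si](C)(C)C(C)(C)C)CC1=O)C(C)=C)C(=O)OC
F3 | step 3 | dimethyl 2-{[(1S,5R)-2-oxo-5-(prop-1-en-2-yl)cyclopent-3-en-1-yl]methyl}malonate | COC(=O)C(C[C@H]1[C@@H](C=CC1=O)C(C)=C)C(=O)OC
F4 | step 8 | (3R,3aS,5S,7R,7aR)-3-[(tert-butyldimethylsilyl)oxy]-7-hydroxy-5-(methoxycarbonyl)-3,7-dimethyloctahydro-5H-indene-5-carboxylic acid | OC(=O)[C@@]1(C[C@H]2[C@@H](CC[C@@]2(C)O[Si](C)(C)C(C)(C)C)[C@](C)(O)C1)C(=O)OC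
F5 | step 8 | acyl imidazolide of F4 (imidazol-1-ylcarbonyl equatorial, CO2Me axial) | O=C(n1ccnc1)[C@@]1(C[C@H]2[C@@H](CC[C@@]2(C)O[Si](C)(C)C(C)(C)C)[C@](C)(O)C1)C(=O)OC
F6 | step 7 | spiro-epoxide of 12 at C7' (oxygen equatorial, CH2 axial) | COC(=O)C1(C(=O)OC)C[C@H]2[C@@H](CC[C@@]2(C)O[Si](C)(C)C(C)(C)C)[C@@]3(CO3)C1
F7 | step 7 | C7' tertiary alcohol carrying an axial phenylselanylmethyl group | COC(=O)C1(C(=O)OC)C[C@H]2[C@@H](CC[C@@]2(C)O[Si](C)(C)C(C)(C)C)[C@](C[Se]c3ccccc3)(O)C1
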